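The numbers of this flask come from no measurement, and the outcome is calculated.

The second intermediate forms far faster than the starting material opens, 0.833 s against 15.2 s, so in teal it waits for the open intermediate and decays meanwhile.

the same everywhere: time 2.5 min
- teal: starting material 10 mM (fed, over 30 s); partner 20.0 mM; all else is in the flask from the start; the feed brings no volume worth counting
- grey: starting material 10 mM; partner 20.0 mM; everything together at the start
- green: starting material 10 mM; partner 20.0 mM (fed, over 30 s); all else is in the flask from the start; the feed brings no volume worth counting

- the flask that comes out highest in amount of target, in percent of the starting material charged, or "all alike" when all lie within 1.5 percentage points (teal / grey / green / all alike)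
- target at the end, in percent of the starting material charged, teal
- target at the end, in percent of the starting material charged, grey
- target at the end, in percent of the starting material charged, green

- where a step has two of a species, its rate is k times that concentration squared, and two are used at each turn
- run time (teal): 2.5 min

    2 second intermediate → homo product (k1 = 0.26 M⁻¹ s⁻¹)
    partner → second intermediate (k2 = 1.2 s⁻¹)
    open intermediate + second intermediate → target (k3 = 14 M⁻¹ s⁻¹)
    second intermediate → decomposed reagent (k4 = 0.021 s⁻¹)
    starting material ⇌ open intermediate (K5 = 2.9, k5 = 0.066 s⁻¹)

I reckon teal in fractions of the starting material charge. My quantity is the surviving reagent: the second intermediate still alive when the charge has opened, counted as if none had been captured, with decay and homocoupling both taken. The crude upper bound is the charge itself, 100%, and the crude lower bound is zero. I narrow them, as estimates, with two arrival times.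

Mean arrival, half the feed plus one opening lifetime: 30.2 s

Surviving reagent then, my upper figure: 86.2%

Last arrival, the whole feed plus one opening lifetime: 45.2 s

Surviving reagent then, my lower figure: 59.5%

This is a working bracket, not a proof. Grey's mean arrival is one opening lifetime, and its surviving reagent of 128% exceeds the charge, so the count sets no ceiling for grey. Green feeds the partner, so I do not use the count there.

The forecast picks green, with green at 94% (90% to 97%), grey at 86.5% (83% to 90%) and teal at 71.5% (67% to 76%). Of teal it says “feeding the starting material delays open intermediate further, so more reagent decays first”. Its teal value lies inside my bracket.

The simulation gives green as highest: green 94.8%, grey 87.7%, teal 71.0%.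

Teal's 71.0% falls inside the bracket, at 82.4% of the surviving reagent at mean arrival. At the end, teal holds 0.0117 mM of second intermediate beside 21.5% of open intermediate.

For teal's neighbour with 5.0 mM of partner, the count gives 25.1% at mean arrival and 18.0% at last arrival. That neighbour's computed target is 25.2%, level with the mean-arrival figure.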